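**Retrosynthetic overview**

1. The target comes from a Cope ([3,3]) shift of the allyl group from C3a to C5 of the cross-conjugated 3a-allyl dienone; the shift is suprafacial, so C3a chirality becomes C5 chirality.
2. The 3a-allyl dienone comes from C4–C5 dehydrogenation of a bicyclic vinylogous ester (hexahydrobenzofuranone).
3. Key step: that bicycle is made in one pot from an acyclic α-allyl γ-silyloxy ester and 3-methoxybut-3-en-2-one by Michael addition, Claisen condensation and cyclodehydration. The carbocycle closes first (C3a–C4, then C7–C7a), the dihydrofuran second (O1–C7a).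
4. The acyclic ester comes from anti methyl-cuprate addition and allylation of an (S,E)-γ-silyloxy enoate, itself from asymmetric propiolate alkynylation of 3,4,5-trimethoxybenzaldehyde and trans-reduction.

Assumption: ring positions of all intermediates use benzofuran numbering (O1, C2, C3, C3a, C4–C7, C7a); Ar = 3,4,5-trimethoxyphenyl, TBS = tert-butyl(dimethyl)silyl.

**Route**

Step 1
Reactants: 1 3,4,5-trimethoxybenzaldehyde; 2 methyl propiolate
Product: 3 methyl (R)-4-hydroxy-4-(3,4,5-trimethoxyphenyl)but-2-ynoate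
Conditions: Me2Zn (3 equiv), ProPhenol ligand (antipode giving the R alcohol, 20 mol %), Ph3PO (40 mol %), toluene, 4 °C; aq. NH4Cl
Reagents that add atoms: none
Why: Catalytic enantioselective aldehyde alkynylation (dinuclear zinc–ProPhenol, Trost type) sets the benzylic carbinol, the future C2; the descriptor is R here only because the alkynyl group outranks the aryl group.

Step 2
Reactants: 3 methyl (R)-4-hydroxy-4-(3,4,5-trimethoxyphenyl)but-2-ynoate
Product: 4 methyl (S,E)-4-hydroxy-4-(3,4,5-trimethoxyphenyl)but-2-enoate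
Conditions: NaAlH2(OCH2CH2OCH3)2 (2 equiv), THF, −72 °C; 1 M HCl
Reagents that add atoms: none
Why: Alkoxide-directed trans-hydroalumination of the γ-hydroxy ynoate and protonolysis give the E-enoate without touching the ester or the stereocentre (same spatial arrangement, descriptor now S).

Step 3
Reactants: 4 methyl (S,E)-4-hydroxy-4-(3,4,5-trimethoxyphenyl)but-2-enoate
Product: 5 methyl (S,E)-4-{[tert-butyl(dimethyl)silyl]oxy}-4-(3,4,5-trimethoxyphenyl)but-2-enoate
Conditions: TBSCl, imidazole, DMF, 23 °C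
Reagents that add atoms: tert-butyldimethylsilyl chloride (TBSCl), CC(C)(C)[Si](C)(C)Cl
Why: Silyl ether formation keeps the chain acyclic (no lactonisation) and provides the bulky γ-substituent that directs the next two C–C bond formations.

Step 4
Reactants: 5 methyl (S,E)-4-{[tert-butyl(dimethyl)silyl]oxy}-4-(3,4,5-trimethoxyphenyl)but-2-enoate
Product: 7 methyl (3S,4S)-4-{[tert-butyl(dimethyl)silyl]oxy}-3-methyl-4-(3,4,5-trimethoxyphenyl)butanoate, via silyl ketene acetal 6 (not isolated)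
Conditions: Me2CuLi (from CuI and 2 MeLi, 2.5 equiv), TMSCl, THF, −78 °C; aq. NH4Cl/NH3
Reagents that add atoms: lithium dimethylcuprate (Me2CuLi), [Li+].C[Cu-]C
Why: TMSCl-accelerated Gilman cuprate conjugate addition to an E-γ-silyloxy enoate gives the 3,4-anti adduct (inside-alkoxy Felkin-type attack anti to the aryl group), which sets C3 as S and corresponds to the trans 2-aryl-3-methyl relationship of the target.

Step 5
Reactants: 7 methyl (3S,4S)-4-{[tert-butyl(dimethyl)silyl]oxy}-3-methyl-4-(3,4,5-trimethoxyphenyl)butanoate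
Product: 8 methyl (3S,4S)-2-allyl-4-{[tert-butyl(dimethyl)silyl]oxy}-3-methyl-4-(3,4,5-trimethoxyphenyl)butanoate (C2 epimers)
Conditions: LiN(iPr)2, THF, −78 °C; allyl bromide, DMPU, −78 → −20 °C
Reagents that add atoms: allyl bromide, C=CCBr
Why: Ester enolate alkylation installs the allyl group; the new C2 centre need not be controlled because it is planarised again as an enolate in step 7.

Step 6
Reactants: 9 3,3-dimethoxybutan-2-one
Product: 10 3-methoxybut-3-en-2-one
Conditions: TsOH·H2O (1 mol %), hydroquinone (trace), 140 °C, methanol distilled off; product distilled and used fresh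
Reagents that add atoms: none
Why: Acid-catalysed loss of methanol from the α-keto ketal (ketal to enol ether elimination) gives the α-methoxy vinyl ketone used as the four-carbon annulation partner.

Step 7
Reactants: 8 methyl (3S,4S)-2-allyl-4-{[tert-butyl(dimethyl)silyl]oxy}-3-methyl-4-(3,4,5-trimethoxyphenyl)butanoate (C2 epimers); 10 3-methoxybut-3-en-2-one
Product: 14 (2S,3S,3aS)-3a-allyl-5-methoxy-3-methyl-2-(3,4,5-trimethoxyphenyl)-3,3a,4,5-tetrahydro-1-benzofuran-6(2H)-one (C5 epimers), via Michael adduct 11 (not isolated), via silyloxy dione 12 (not isolated), via hydroxy dione 13 (not isolated)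
Conditions: LiN(iPr)2 (1.1 equiv), THF, −78 → −40 °C; 10 (1.3 equiv), −78 → −30 °C; KOtBu (2 equiv), t-BuOH/THF, 0 → 45 °C; then 3 M HCl, THF, 45 °C
Reagents that add atoms: none
Why: Michael addition–Claisen (Dieckmann-type) condensation–cyclodehydration cascade, the ester/vinyl ketone route to 4,4-disubstituted cyclohexane-1,3-diones: the tetrasubstituted ester enolate of 8 adds to 10 on the face anti to the bulky CH(OTBS)Ar group in the A(1,3)-minimised conformer (C3–H eclipsing the enolate), which fixes the quaternary C3a with allyl cis to the C3 methyl, the equilibrated methyl ketone enolate then acylates on the ester to close the carbocycle, and acid removes the silyl group so that the C2 hydroxyl condenses with the vinylogous acid to close the dihydrofuran as a cyclic vinylogous ester.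

Step 8
Reactants: 14 (2S,3S,3aS)-3a-allyl-5-methoxy-3-methyl-2-(3,4,5-trimethoxyphenyl)-3,3a,4,5-tetrahydro-1-benzofuran-6(2H)-one (C5 epimers)
Product: 16 (2S,3S,3aR)-3a-allyl-5-methoxy-3-methyl-2-(3,4,5-trimethoxyphenyl)-3,3a-dihydro-1-benzofuran-6(2H)-one, via selenide 15 (not isolated)
Conditions: LiN(iPr)2 (1.2 equiv), THF, −78 °C; PhSeCl (1.05 equiv); then H2O2 (30 %), pyridine, CH2Cl2, 0 → 23 °C
Reagents that add atoms: none
Why: Kinetic α′-deprotonation of the vinylogous ester at C5 (Stork–Danheiser site selectivity), selenenylation and selenoxide syn-elimination toward the only β-hydrogens (C4) give the α-methoxy enone; the uncontrolled C5 centre disappears and C3a keeps its configuration (descriptor changes to R by priority only).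

Step 9
Reactants: 16 (2S,3S,3aR)-3a-allyl-5-methoxy-3-methyl-2-(3,4,5-trimethoxyphenyl)-3,3a-dihydro-1-benzofuran-6(2H)-one
Product: 17 (2S,3S,5S)-5-allyl-5-methoxy-3-methyl-2-(3,4,5-trimethoxyphenyl)-3,5-dihydro-1-benzofuran-6(2H)-one
Conditions: toluene (0.02 M, degassed), 110 °C, sealed tube; stopped as soon as 16 is consumed
Reagents that add atoms: none
Why: Thermal Cope ([3,3]) rearrangement of the allyl–C3a–C4=C5 1,5-diene: the allyl group migrates suprafacially on the face it occupies at C3a, so the 3aR centre becomes the 5S centre, and the shift is driven by formation of the linearly conjugated push–pull dienone and relief of the congested ring-fusion quaternary carbon.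

**Compound list**

1 | 3,4,5-trimethoxybenzaldehyde | COc1cc(C=O)cc(OC)c1OC | starting material
2 | methyl propiolate (methyl prop-2-ynoate) | C#CC(=O)OC | starting material
3 | methyl (R)-4-hydroxy-4-(3,4,5-trimethoxyphenyl)but-2-ynoate | COC(=O)C#C[C@H](O)c1cc(OC)c(OC)c(OC)c1 | intermediate
4 | methyl (S,E)-4-hydroxy-4-(3,4,5-trimethoxyphenyl)but-2-enoate | COC(=O)/C=C/[C@H](O)c1cc(OC)c(OC)c(OC)c1 | intermediate
5 | methyl (S,E)-4-{[tert-butyl(dimethyl)silyl]oxy}-4-(3,4,5-trimethoxyphenyl)but-2-enoate | COC(=O)/C=C/[C@H](O[Si](C)(C)C(C)(C)C)c1cc(OC)c(OC)c(OC)c1 | intermediate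
6 | {[(3S,4S)-4-{[tert-butyl(dimethyl)silyl]oxy}-1-methoxy-3-methyl-4-(3,4,5-trimethoxyphenyl)but-1-en-1-yl]oxy}trimethylsilane (silyl ketene acetal of 7, E/Z mixture) | COC(O[Si](C)(C)C)=C[C@H](C)[C@H](O[Si](C)(C)C(C)(C)C)c1cc(OC)c(OC)c(OC)c1 | intermediate
7 | methyl (3S,4S)-4-{[tert-butyl(dimethyl)silyl]oxy}-3-methyl-4-(3,4,5-trimethoxyphenyl)butanoate | COC(=O)C[C@H](C)[C@H](O[Si](C)(C)C(C)(C)C)c1cc(OC)c(OC)c(OC)c1 | intermediate
8 | methyl (3S,4S)-2-allyl-4-{[tert-butyl(dimethyl)silyl]oxy}-3-methyl-4-(3,4,5-trimethoxyphenyl)butanoate (C2 epimers) | COC(=O)C(CC=C)[C@H](C)[C@H](O[Si](C)(C)C(C)(C)C)c1cc(OC)c(OC)c(OC)c1 | intermediate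
9 | 3,3-dimethoxybutan-2-one | CC(=O)C(C)(OC)OC | starting material
10 | 3-methoxybut-3-en-2-one | CC(=O)C(=C)OC | intermediate
11 | methyl (2S,3S,4S)-2-allyl-4-{[tert-butyl(dimethyl)silyl]oxy}-2-(2-methoxy-3-oxobutyl)-3-methyl-4-(3,4,5-trimethoxyphenyl)butanoate (epimers at the methoxy carbon; present as its enolate) | COC(=O)[C@@](CC=C)(CC(OC)C(C)=O)[C@H](C)[C@H](O[Si](C)(C)C(C)(C)C)c1cc(OC)c(OC)c(OC)c1 | intermediate
12 | (4S)-4-allyl-4-[(2S,3S)-3-{[tert-butyl(dimethyl)silyl]oxy}-3-(3,4,5-trimethoxyphenyl)butan-2-yl]-6-methoxycyclohexane-1,3-dione (C6 epimers) | C=CC[C@]1(CC(OC)C(=O)CC1=O)[C@H](C)[C@H](O[Si](C)(C)C(C)(C)C)c1cc(OC)c(OC)c(OC)c1 | intermediate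
13 | (4S)-4-allyl-4-[(2S,3S)-3-hydroxy-3-(3,4,5-trimethoxyphenyl)butan-2-yl]-6-methoxycyclohexane-1,3-dione (C6 epimers) | C=CC[C@]1(CC(OC)C(=O)CC1=O)[C@H](C)[C@H](O)c1cc(OC)c(OC)c(OC)c1 | intermediate
14 | (2S,3S,3aS)-3a-allyl-5-methoxy-3-methyl-2-(3,4,5-trimethoxyphenyl)-3,3a,4,5-tetrahydro-1-benzofuran-6(2H)-one (C5 epimers) | C=CC[C@@]12CC(OC)C(=O)C=C1O[C@H](c1cc(OC)c(OC)c(OC)c1)[C@H]2C | intermediate
15 | (2S,3S,3aS)-3a-allyl-5-methoxy-3-methyl-5-(phenylselanyl)-2-(3,4,5-trimethoxyphenyl)-3,3a,4,5-tetrahydro-1-benzofuran-6(2H)-one (C5 epimers) | C=CC[C@@]12CC(OC)([Se]c3ccccc3)C(=O)C=C1O[C@H](c1cc(OC)c(OC)c(OC)c1)[C@H]2C | intermediate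
16 | (2S,3S,3aR)-3a-allyl-5-methoxy-3-methyl-2-(3,4,5-trimethoxyphenyl)-3,3a-dihydro-1-benzofuran-6(2H)-one | C=CC[C@@]12C=C(OC)C(=O)C=C1O[C@H](c1cc(OC)c(OC)c(OC)c1)[C@H]2C | intermediate
17 | (2S,3S,5S)-5-allyl-5-methoxy-3-methyl-2-(3,4,5-trimethoxyphenyl)-3,5-dihydro-1-benzofuran-6(2H)-one | C=CC[C@]1(OC)C=C2C(=CC1=O)O[C@H](c1cc(OC)c(OC)c(OC)c1)[C@H]2C | target

**Step count and risks**

Total step count: 9 (eight in the main line plus one to make enone 10). Longest linear sequence: 8 steps (steps 1–5 and 7–9).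

The three steps most likely to fail:

First, step 7. A hindered tetrasubstituted ester enolate must add 1,4 to an α-methoxy enone that can instead be deprotonated or polymerise. The Claisen closure is onto a neopentyl-type ester. The C3a configuration rests on acyclic A(1,3) control, and a wrong C3a epimer would end as the C5 epimer of the target. The fallback uses a lactone template and stepwise ring construction; it sets out from 7 and comes back at 14. Aqueous HCl in THF cleaves the silyl ether and the hydroxy ester lactonises to (4S,5S)-4-methyl-5-(3,4,5-trimethoxyphenyl)oxolan-2-one F1. LiN(iPr)2 and allyl bromide give (3S,4S,5S)-3-allyl-4-methyl-5-(3,4,5-trimethoxyphenyl)oxolan-2-one F2. Its lithium enolate adds to 10 on the ring face anti to the C4 methyl (cyclic control, the second α-substituent enters trans to methyl) to give (3S,4S,5S)-3-allyl-3-(2-methoxy-3-oxobutyl)-4-methyl-5-(3,4,5-trimethoxyphenyl)oxolan-2-one F3, which is isolated. KOtBu then closes the carbocycle by attack of the methyl ketone enolate on the lactone carbonyl, and aqueous HCl recloses the dihydrofuran to give 14.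

Second, step 4. The anti selectivity could erode with a γ-aryl γ-silyloxy enoate, and the cuprate could reductively cleave or displace the benzylic silyloxy group. The fallback sets the C2/C3 pair by reagent-controlled crotylation instead; it sets out from 1 and comes back at 7. (E)-Crotyl-B(Ipc)2 (the (−)-Ipc antipode) in THF at −78 °C, then NaOH/H2O2, gives (1S,2S)-2-methyl-1-(3,4,5-trimethoxyphenyl)but-3-en-1-ol F4. TBSCl and imidazole give tert-butyl(dimethyl){[(1S,2S)-2-methyl-1-(3,4,5-trimethoxyphenyl)but-3-en-1-yl]oxy}silane F5. 9-BBN then NaOH/H2O2 gives (3S,4S)-4-{[tert-butyl(dimethyl)silyl]oxy}-3-methyl-4-(3,4,5-trimethoxyphenyl)butan-1-ol F6. TEMPO/NaOCl/NaClO2 gives (3S,4S)-4-{[tert-butyl(dimethyl)silyl]oxy}-3-methyl-4-(3,4,5-trimethoxyphenyl)butanoic acid F7, and MeI/K2CO3 gives 7.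

Third, step 9. The allyl group can also shift to C7, after which enolisation gives an aromatic 7-allylphenol irreversibly. On prolonged heating 17 can also go on by retro-Claisen to the aromatic allyl ether. The fallback blocks C7; it sets out from 16 and comes back at 17. NBS in CH2Cl2 at 0 °C brominates the nucleophilic α-carbon of the vinylogous ester to give (2S,3S,3aR)-3a-allyl-7-bromo-5-methoxy-3-methyl-2-(3,4,5-trimethoxyphenyl)-3,3a-dihydro-1-benzofuran-6(2H)-one F8. A shift to C7 now gives a product that cannot aromatise and can revert, so heating at the lowest effective temperature funnels material to (2S,3S,5S)-5-allyl-7-bromo-5-methoxy-3-methyl-2-(3,4,5-trimethoxyphenyl)-3,5-dihydro-1-benzofuran-6(2H)-one F9. Bu3SnH with catalytic Pd(PPh3)4 removes the bromine to give 17.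

**Further compounds**

F1 | step 7 | (4S,5S)-4-methyl-5-(3,4,5-trimethoxyphenyl)oxolan-2-one | O=C1C[C@H](C)[C@@H](c2cc(OC)c(OC)c(OC)c2)O1
F2 | step 7 | (3S,4S,5S)-3-allyl-4-methyl-5-(3,4,5-trimethoxyphenyl)oxolan-2-one | O=C1[C@@H](CC=C)[C@H](C)[C@@H](c2cc(OC)c(OC)c(OC)c2)O1
F3 | step 7 | (3S,4S,5S)-3-allyl-3-(2-methoxy-3-oxobutyl)-4-methyl-5-(3,4,5-trimethoxyphenyl)oxolan-2-one (epimers at the methoxy carbon) | O=C1[C@@](CC=C)(CC(OC)C(C)=O)[C@H](C)[C@@H](c2cc(OC)c(OC)c(OC)c2)O1
F4 | step 4 | (1S,2S)-2-methyl-1-(3,4,5-trimethoxyphenyl)but-3-en-1-ol | C=C[C@H](C)[C@H](O)c1cc(OC)c(OC)c(OC)c1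
F5 | step 4 | tert-butyl(dimethyl){[(1S,2S)-2-methyl-1-(3,4,5-trimethoxyphenyl)but-3-en-1-yl]oxy}silane | C=C[C@H](C)[C@H](O[Si](C)(C)C(C)(C)C)c1cc(OC)c(OC)c(OC)c1
F6 | step 4 | (3S,4S)-4-{[tert-butyl(dimethyl)silyl]oxy}-3-methyl-4-(3,4,5-trimethoxyphenyl)butan-1-ol | OCC[C@H](C)[C@H](O[Si](C)(C)C(C)(C)C)c1cc(OC)c(OC)c(OC)c1
F7 | step 4 | (3S,4S)-4-{[tert-butyl(dimethyl)silyl]oxy}-3-methyl-4-(3,4,5-trimethoxyphenyl)butanoic acid | OC(=O)C[C@H](C)[C@H](O[Si](C)(C)C(C)(C)C)c1cc(OC)c(OC)c(OC)c1
F8 | step 9 | (2S,3S,3aR)-3a-allyl-7-bromo-5-methoxy-3-methyl-2-(3,4,5-trimethoxyphenyl)-3,3a-dihydro-1-benzofuran-6(2H)-one | C=CC[C@@]12C=C(OC)C(=O)C(Br)=C1O[C@H](c1cc(OC)c(OC)c(OC)c1)[C@H]2C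
F9 | step 9 | (2S,3S,5S)-5-allyl-7-bromo-5-methoxy-3-methyl-2-(3,4,5-trimethoxyphenyl)-3,5-dihydro-1-benzofuran-6(2H)-one | C=CC[C@]1(OC)C=C2C(=C(Br)C1=O)O[C@H](c1cc(OC)c(OC)c(OC)c1)[C@H]2C
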